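**Retrosynthetic overview**

1. The target is the tris-silyl ether of itself after fluoride desilylation; the C2–C3 bond of the acyl chain (C1 = ketone carbon) is cut into the α-bromo ketone of bis-silylated 2',6'-dihydroxy-4'-methoxyacetophenone (ring, C1, C2) and a B-alkyl-9-BBN made in the flask from the terminal vinyl group of a C3–C18 pentaenyl silyl ether.
2. Enabling feature: the C1 ketone on the 2,6-dioxygenated benzene ring makes C2 an α-keto carbon that can carry bromide (polarity reversed), and the saturated C3–C4–C5 run lets C3 arrive as the C3=C4 vinyl group, the only monosubstituted alkene of the pentaene; two donor carbons are joined by a boron-ate 1,2-shift.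
3. Pentaene: C12=C13 by Z-selective Wittig reaction of a γ-silyloxy (E)-enal with the (Z)-hex-3-enyl ylide; C6=C7 by Lindlar reduction of a skipped enyne made by copper-catalysed allylation; C9 (R) by chiral-phosphoric-acid-catalysed propargylboration of fumaraldehyde mono(dimethyl acetal).
4. No ring is formed in the route: the benzene ring is bought as 2',6'-dihydroxy-4'-methoxyacetophenone.

Key step: step 11

Remark: locants C1–C18 are those of the acyl chain of the target. (R)-TRIP is assumed to direct the propargyl group to the Re face of the enal carbonyl, as it does for aryl aldehydes; should Mosher ester analysis of the carbinol show the opposite sense, (S)-TRIP would be used without other change.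

**Route**

Step 1
Reactants: 1 (E)-4,4-dimethoxybut-2-enal; 2 allenylboronic acid pinacol ester
Product: 4 (4R,5E)-7,7-dimethoxyhept-5-en-1-yn-4-ol, via pinacol borate 3 (not isolated)
Conditions: (R)-TRIP (10–20 mol %), 4 Å MS, toluene, 0 °C; aq NaHCO3 work-up
Reagents that add atoms: none
Why: Chiral phosphoric acid-catalysed propargylboration of an aldehyde, in which the phosphate activates the boronate and holds the formyl group in a closed six-membered SE2' transition state where only the γ-carbon of the allenyl group attacks, so the homopropargylic carbinol should form with the (R)-catalyst exposing the Re face to give the R centre, while the product stays masked as borate 3 and the dry medium keeps the acetal intact.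

Step 2
Reactants: 4 (4R,5E)-7,7-dimethoxyhept-5-en-1-yn-4-ol
Product: 5 tert-butyl{[(4R,5E)-7,7-dimethoxyhept-5-en-1-yn-4-yl]oxy}dimethylsilane
Conditions: TBSCl, imidazole, DMF, 0 °C → rt
Reagents that add atoms: tert-butyldimethylsilyl chloride, CC(C)(C)[Si](C)(C)Cl
Why: Standard imidazole-promoted silylation of a secondary alcohol, under which the dimethyl acetal and the terminal alkyne are inert.

Step 3
Reactants: 5 tert-butyl{[(4R,5E)-7,7-dimethoxyhept-5-en-1-yn-4-yl]oxy}dimethylsilane; 6 allyl bromide
Product: 7 tert-butyl{[(2E,4R)-1,1-dimethoxydeca-2,9-dien-6-yn-4-yl]oxy}dimethylsilane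
Conditions: CuI (10 mol %), Bu4NI (10 mol %), K2CO3, DMF, rt
Reagents that add atoms: none
Why: Copper(I)-catalysed coupling of a terminal alkyne with allyl bromide through the copper acetylide should give the skipped enyne, the mild carbonate base avoiding isomerisation to an allene or a conjugated enyne.

Step 4
Reactants: 7 tert-butyl{[(2E,4R)-1,1-dimethoxydeca-2,9-dien-6-yn-4-yl]oxy}dimethylsilane
Product: 8 tert-butyl{[(2E,4R,6Z)-1,1-dimethoxydeca-2,6,9-trien-4-yl]oxy}dimethylsilane
Conditions: H2 (1 atm), Lindlar catalyst, quinoline, EtOAc/hexane, 0 °C → rt, stopped after 1 equiv H2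
Reagents that add atoms: none
Why: Lindlar semihydrogenation delivers hydrogen syn on the poisoned palladium surface to give the Z alkene, the alkyne binding far more strongly than the vinyl group or the E alkene.

Step 5
Reactants: 8 tert-butyl{[(2E,4R,6Z)-1,1-dimethoxydeca-2,6,9-trien-4-yl]oxy}dimethylsilane
Product: 9 (2E,4R,6Z)-4-[(tert-butyldimethylsilyl)oxy]deca-2,6,9-trienal
Conditions: PPTS (cat.), THF/H2O, rt
Reagents that add atoms: water, O
Why: Acid-catalysed hydrolysis of an allylic dimethyl acetal, which ionises readily under PPTS while the secondary silyl ether and the skipped diene are stable and the E enal geometry is retained.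

Step 6
Reactants: 10 (Z)-hex-3-en-1-ol
Product: 11 (Z)-1-iodohex-3-ene
Conditions: I2, PPh3, imidazole, CH2Cl2, 0 °C → rt
Reagents that add atoms: iodine, II
Why: Garegg–Samuelsson (Appel-type) iodination, an SN2 displacement of the alkoxyphosphonium ion at a primary carbon that leaves the remote Z alkene untouched.

Step 7
Reactants: 11 (Z)-1-iodohex-3-ene
Product: 12 [(Z)-hex-3-en-1-yl]triphenylphosphonium iodide
Conditions: PPh3, MeCN, reflux
Reagents that add atoms: triphenylphosphine, c1ccc(cc1)P(c1ccccc1)c1ccccc1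
Why: SN2 quaternisation of triphenylphosphine by a primary iodide.

Step 8
Reactants: 9 (2E,4R,6Z)-4-[(tert-butyldimethylsilyl)oxy]deca-2,6,9-trienal; 12 [(Z)-hex-3-en-1-yl]triphenylphosphonium iodide
Product: 14 tert-butyl{[(4Z,7R,8E,10Z,13Z)-hexadeca-1,4,8,10,13-pentaen-7-yl]oxy}dimethylsilane, via phosphorus ylide 13 (not isolated)
Conditions: NaHMDS, THF, −78 → 0 °C; then 9, −78 °C → rt
Reagents that add atoms: none
Why: Wittig reaction of a non-stabilised ylide under lithium-free conditions at low temperature, where the kinetically formed cis-oxaphosphetane should collapse to the Z C12=C13 alkene while the E alkene of the enal, the silyloxy centre and the Z alkene of the ylide are carried through.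

Step 9
Reactants: 15 1-(2,6-dihydroxy-4-methoxyphenyl)ethan-1-one
Product: 16 1-{2,6-bis[(tert-butyldimethylsilyl)oxy]-4-methoxyphenyl}ethan-1-one
Conditions: TBSCl (2.5 equiv), imidazole, DMF, rt → 40 °C
Reagents that add atoms: tert-butyldimethylsilyl chloride, CC(C)(C)[Si](C)(C)Cl
Why: Silylation of both chelated phenols with excess silyl chloride; the bis-silyl ether prevents cyclisation of the later α-bromo ketone to a benzofuranone and is removable by fluoride.

Step 10
Reactants: 16 1-{2,6-bis[(tert-butyldimethylsilyl)oxy]-4-methoxyphenyl}ethan-1-one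
Product: 18 2-bromo-1-{2,6-bis[(tert-butyldimethylsilyl)oxy]-4-methoxyphenyl}ethan-1-one, via TMS enol ether 17 (not isolated)
Conditions: TMSOTf, Et3N, CH2Cl2, 0 °C; then NBS, THF, −78 °C
Reagents that add atoms: N-bromosuccinimide, O=C1CCC(=O)N1Br
Why: Soft enolisation to the trimethylsilyl enol ether followed by electrophilic bromination with NBS, the enol ether being far more nucleophilic than the silyloxy-flanked ring carbons, so monobromination at the methyl carbon should occur without free enolate or hydrogen bromide.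

Step 11
Reactants: 14 tert-butyl{[(4Z,7R,8E,10Z,13Z)-hexadeca-1,4,8,10,13-pentaen-7-yl]oxy}dimethylsilane; 18 2-bromo-1-{2,6-bis[(tert-butyldimethylsilyl)oxy]-4-methoxyphenyl}ethan-1-one
Product: 21 (6Z,9R,10E,12Z,15Z)-1-{2,6-bis[(tert-butyldimethylsilyl)oxy]-4-methoxyphenyl}-9-[(tert-butyldimethylsilyl)oxy]octadeca-6,10,12,15-tetraen-1-one, via B-alkyl-9-BBN 19 (not isolated), via boron enolate 20 (not isolated)
Conditions: 9-BBN (1.0 equiv), THF, 0 °C → rt; then 18, 0 °C; then potassium 2,6-di-tert-butylphenoxide (from KOtBu and 2,6-di-tert-butylphenol), THF, 0 °C; aq NH4Cl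
Reagents that add atoms: none
Why: 9-BBN should add anti-Markovnikov and only to the monosubstituted C3=C4 vinyl group, the four 1,2-disubstituted alkenes reacting far more slowly, to give the primary borane 19. The hindered phenoxide then enolises bromo ketone 18, the bromo enolate binds boron through carbon, and the primary alkyl group migrates from boron to C2 with loss of bromide (1,2-metallate shift); the α-boryl ketone tautomerises to boron enolate 20 (drawn as the Z(O) isomer, geometry immaterial), which is protonated on work-up. The closest known reaction type is the Brown α-alkylation of α-bromo ketones, phenacyl bromide included, with B-alkyl-9-BBN reagents under potassium 2,6-di-tert-butylphenoxide, in which the bicyclic boron framework does not migrate. No ring is closed and no stereocentre is created; C9 and the four alkene geometries are only carried through. The step needs chemoselective hydroboration, substitution at C2 in preference to self-condensation or attack on the aryl silyl ethers, and monoalkylation; these are secured by the single vinyl group, by a base too hindered to bind boron or silicon and too weak to deprotonate the product ketone, and by the single displaceable bromide.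

Step 12
Reactants: 21 (6Z,9R,10E,12Z,15Z)-1-{2,6-bis[(tert-butyldimethylsilyl)oxy]-4-methoxyphenyl}-9-[(tert-butyldimethylsilyl)oxy]octadeca-6,10,12,15-tetraen-1-one
Product: 22 (6Z,9R,10E,12Z,15Z)-1-(2,6-dihydroxy-4-methoxyphenyl)-9-hydroxyoctadeca-6,10,12,15-tetraen-1-one
Conditions: TBAF, AcOH, THF, 0 °C → rt
Reagents that add atoms: none
Why: Fluoride-mediated cleavage of the two aryl silyl ethers and the allylic silyl ether, buffered with acetic acid so that neither the skipped polyene nor the dienyl carbinol meets strong base or acid, and no stereocentre or alkene is touched.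

**Compound list**

1 | (E)-4,4-dimethoxybut-2-enal (fumaraldehyde mono(dimethyl acetal)) | COC(OC)/C=C/C=O | starting material
2 | allenylboronic acid pinacol ester | C=C=CB1OC(C)(C)C(C)(C)O1 | starting material
3 | 2-{[(4R,5E)-7,7-dimethoxyhept-5-en-1-yn-4-yl]oxy}-4,4,5,5-tetramethyl-1,3,2-dioxaborolane (pinacol borate of 4) | COC(OC)/C=C/[C@H](OB1OC(C)(C)C(C)(C)O1)CC#C | intermediate
4 | (4R,5E)-7,7-dimethoxyhept-5-en-1-yn-4-ol | COC(OC)/C=C/[C@H](O)CC#C | intermediate
5 | tert-butyl{[(4R,5E)-7,7-dimethoxyhept-5-en-1-yn-4-yl]oxy}dimethylsilane | COC(OC)/C=C/[C@H](O[Si](C)(C)C(C)(C)C)CC#C | intermediate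
6 | allyl bromide | C=CCBr | starting material
7 | tert-butyl{[(2E,4R)-1,1-dimethoxydeca-2,9-dien-6-yn-4-yl]oxy}dimethylsilane | COC(OC)/C=C/[C@H](O[Si](C)(C)C(C)(C)C)CC#CCC=C | intermediate
8 | tert-butyl{[(2E,4R,6Z)-1,1-dimethoxydeca-2,6,9-trien-4-yl]oxy}dimethylsilane | COC(OC)/C=C/[C@H](O[Si](C)(C)C(C)(C)C)C/C=C\CC=C | intermediate
9 | (2E,4R,6Z)-4-[(tert-butyldimethylsilyl)oxy]deca-2,6,9-trienal | O=C/C=C/[C@H](O[Si](C)(C)C(C)(C)C)C/C=C\CC=C | intermediate
10 | (Z)-hex-3-en-1-ol | CC/C=C\CCO | starting material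
11 | (Z)-1-iodohex-3-ene | CC/C=C\CCI | intermediate
12 | [(Z)-hex-3-en-1-yl]triphenylphosphonium iodide | CC/C=C\CC[P+](c1ccccc1)(c1ccccc1)c1ccccc1.[I-] | intermediate
13 | [(Z)-hex-3-en-1-ylidene]triphenylphosphorane | CC/C=C\CC=P(c1ccccc1)(c1ccccc1)c1ccccc1 | intermediate
14 | tert-butyl{[(4Z,7R,8E,10Z,13Z)-hexadeca-1,4,8,10,13-pentaen-7-yl]oxy}dimethylsilane | CC/C=C\C/C=C\C=C\[C@H](O[Si](C)(C)C(C)(C)C)C/C=C\CC=C | intermediate
15 | 1-(2,6-dihydroxy-4-methoxyphenyl)ethan-1-one | CC(=O)c1c(O)cc(OC)cc1O | starting material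
16 | 1-{2,6-bis[(tert-butyldimethylsilyl)oxy]-4-methoxyphenyl}ethan-1-one | CC(=O)c1c(O[Si](C)(C)C(C)(C)C)cc(OC)cc1O[Si](C)(C)C(C)(C)C | intermediate
17 | ({1-[2,6-bis(tert-butyldimethylsilyloxy)-4-methoxyphenyl]ethenyl}oxy)trimethylsilane | C=C(O[Si](C)(C)C)c1c(O[Si](C)(C)C(C)(C)C)cc(OC)cc1O[Si](C)(C)C(C)(C)C | intermediate
18 | 2-bromo-1-{2,6-bis[(tert-butyldimethylsilyl)oxy]-4-methoxyphenyl}ethan-1-one | BrCC(=O)c1c(O[Si](C)(C)C(C)(C)C)cc(OC)cc1O[Si](C)(C)C(C)(C)C | intermediate
19 | 9-{(4Z,7R,8E,10Z,13Z)-7-[(tert-butyldimethylsilyl)oxy]hexadeca-4,8,10,13-tetraen-1-yl}-9-borabicyclo[3.3.1]nonane | CC/C=C\C/C=C\C=C\[C@H](O[Si](C)(C)C(C)(C)C)C/C=C\CCCB1C2CCCC1CCC2 | intermediate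
20 | 9-BBN enol borinate of 21 (Z(O) isomer drawn) | CC/C=C\C/C=C\C=C\[C@H](O[Si](C)(C)C(C)(C)C)C/C=C\CCC/C=C(\OB1C2CCCC1CCC2)c1c(O[Si](C)(C)C(C)(C)C)cc(OC)cc1O[Si](C)(C)C(C)(C)C | intermediate
21 | (6Z,9R,10E,12Z,15Z)-1-{2,6-bis[(tert-butyldimethylsilyl)oxy]-4-methoxyphenyl}-9-[(tert-butyldimethylsilyl)oxy]octadeca-6,10,12,15-tetraen-1-one | CC/C=C\C/C=C\C=C\[C@H](O[Si](C)(C)C(C)(C)C)C/C=C\CCCCC(=O)c1c(O[Si](C)(C)C(C)(C)C)cc(OC)cc1O[Si](C)(C)C(C)(C)C | intermediate
22 | (6Z,9R,10E,12Z,15Z)-1-(2,6-dihydroxy-4-methoxyphenyl)-9-hydroxyoctadeca-6,10,12,15-tetraen-1-one | CC/C=C\C/C=C\C=C\[C@H](O)C/C=C\CCCCC(=O)c1c(O)cc(OC)cc1O | target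

**Step count and risks**

Total step count: 12. Longest linear sequence: 8 steps (steps 1, 2, 3, 4, 5, 8, 11, 12).

Steps most likely to fail:

Step 11. The potassium bromo enolate may shift a silyl group from an ortho aryl ether to the enolate oxygen, or condense with itself, faster than it is captured by the hindered borane, and the ate complex may not rearrange cleanly. The fallback sets out from 14 and 18 and comes back at 21; it makes the same C2–C3 bond as an alkene and then reduces it. Hydroboration of 14 with 9-BBN (to 19) followed by NaBO3·4H2O oxidation would give the primary alcohol (4Z,7R,8E,10Z,13Z)-7-[(tert-butyldimethylsilyl)oxy]hexadeca-4,8,10,13-tetraen-1-ol F1, and Dess–Martin periodinane/NaHCO3 would give the aldehyde (4Z,7R,8E,10Z,13Z)-7-[(tert-butyldimethylsilyl)oxy]hexadeca-4,8,10,13-tetraenal F2. Separately, 18 and PPh3 (toluene, rt) would give the acylmethyl phosphonium bromide F3, which Et3N would convert into the stabilised acyl phosphorane F4. Wittig olefination of F2 with F4 (toluene, 60 °C) should give the (2E)-enone F5, and conjugate reduction with Stryker's reagent, which leaves isolated and unactivated conjugated alkenes alone, would deliver 21.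

Step 1. Facial discrimination may be insufficient for this γ-acetal enal, or acetal exchange may occur under the acid catalyst. The fallback sets out from 1 and comes back at 4. Zinc-mediated Barbier propargylation of 1 with propargyl bromide (THF, 0 °C) would give the racemic carbinol F6. Lipase resolution (Candida antarctica lipase B, vinyl acetate, MTBE) should, on the Kazlauskas model with the alkenyl group as the large and the propargyl group as the medium substituent, acylate the R enantiomer to the (R)-acetate F7 and leave the (S)-alcohol F8, which is separated. Methanolysis of F7 (K2CO3, MeOH) would give 4.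

Step 4. The vinyl group may be over-reduced and the new alkene isomerised once the alkyne is consumed. The fallback sets out from 5, replaces steps 3 and 4, and comes back at 8. Iodination of the terminal alkyne (NIS, cat. AgNO3, acetone) would give the 1-iodoalkyne F9. cis-Reduction with diimide (2-nitrobenzenesulfonyl hydrazide, Et3N, THF/i-PrOH) would give the (Z)-vinyl iodide F10. Stille coupling with allyltributylstannane (Pd2(dba)3, AsPh3, DMF, rt) should give 8 with retention of the Z geometry.

Further compounds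
F1 | step 11 | (4Z,7R,8E,10Z,13Z)-7-[(tert-butyldimethylsilyl)oxy]hexadeca-4,8,10,13-tetraen-1-ol | CC/C=C\C/C=C\C=C\[C@H](O[Si](C)(C)C(C)(C)C)C/C=C\CCCO
F2 | step 11 | (4Z,7R,8E,10Z,13Z)-7-[(tert-butyldimethylsilyl)oxy]hexadeca-4,8,10,13-tetraenal | CC/C=C\C/C=C\C=C\[C@H](O[Si](C)(C)C(C)(C)C)C/C=C\CCC=O
F3 | step 11 | {2-[2,6-bis(tert-butyldimethylsilyloxy)-4-methoxyphenyl]-2-oxoethyl}triphenylphosphonium bromide | O=C(C[P+](c1ccccc1)(c1ccccc1)c1ccccc1)c1c(O[Si](C)(C)C(C)(C)C)cc(OC)cc1O[Si](C)(C)C(C)(C)C.[Br-]
F4 | step 11 | 1-[2,6-bis(tert-butyldimethylsilyloxy)-4-methoxyphenyl]-2-(triphenylphosphoranylidene)ethan-1-one | O=C(C=P(c1ccccc1)(c1ccccc1)c1ccccc1)c1c(O[Si](C)(C)C(C)(C)C)cc(OC)cc1O[Si](C)(C)C(C)(C)C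
F5 | step 11 | (2E,6Z,9R,10E,12Z,15Z)-1-{2,6-bis[(tert-butyldimethylsilyl)oxy]-4-methoxyphenyl}-9-[(tert-butyldimethylsilyl)oxy]octadeca-2,6,10,12,15-pentaen-1-one | CC/C=C\C/C=C\C=C\[C@H](O[Si](C)(C)C(C)(C)C)C/C=C\CC/C=C/C(=O)c1c(O[Si](C)(C)C(C)(C)C)cc(OC)cc1O[Si](C)(C)C(C)(C)C
F6 | step 1 | racemic (E)-7,7-dimethoxyhept-5-en-1-yn-4-ol | COC(OC)/C=C/C(O)CC#C
F7 | step 1 | (4R,5E)-7,7-dimethoxyhept-5-en-1-yn-4-yl acetate | COC(OC)/C=C/[C@H](OC(C)=O)CC#C
F8 | step 1 | (4S,5E)-7,7-dimethoxyhept-5-en-1-yn-4-ol | COC(OC)/C=C/[C@@H](O)CC#C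
F9 | step 4 | tert-butyl{[(4R,5E)-1-iodo-7,7-dimethoxyhept-5-en-1-yn-4-yl]oxy}dimethylsilane | COC(OC)/C=C/[C@H](O[Si](C)(C)C(C)(C)C)CC#CI
F10 | step 4 | tert-butyl{[(1Z,4R,5E)-1-iodo-7,7-dimethoxyhepta-1,5-dien-4-yl]oxy}dimethylsilane | COC(OC)/C=C/[C@H](O[Si](C)(C)C(C)(C)C)C/C=C\I
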